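The cyclohexane ring is opened at C1–C2, where C1 is the ring carbon bearing the side chain and C2 its acetoxy-substituted neighbour. C1 is allylic to the exocyclic C7 methylene and vicinal to the C2 oxygen, the pattern left when the γ-carbon of an allylmetal adds to an aldehyde with allylic shift. Divalent chromium converts acyclic Z-enal allylic bromide 25 (tartrate-derived C5/C6 acetonide, C8 angelate in place) into cyclohexenol 27, forming C1–C2, closing the six-membered ring, unveiling C7=CH2 and setting C1 and C2 in one operation. Acyl and redox adjustments and a C5-hydroxyl-directed epoxidation then complete the target.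

Key step: step 17

Locants used throughout: ring C1 (side chain), C2 (OAc), C3–C4 (epoxide, C4 carries the methyl), C5 (C=O), C6 (OAc); chain C7 (carries the exocyclic methylene; its one-carbon branch in open-chain compounds is C7′), C8 (angelate carbinol), C9–C11 (prenyl).

Remarks on the chemistry:
- The C7′ hydroxyl is silylated before the angelate is introduced, because the secondary C8 hydroxyl cannot be acylated selectively beside a primary allylic hydroxyl.
- Enone 31 is not epoxidised with a peroxide anion. Axial attack on its all-equatorial half-chair (the carvone pattern) would place the oxirane trans to the C1 side chain, opposite to the target. The oxygen is therefore delivered from the C5 hydroxyl of 32.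
- Assumption: aldehyde 10 is used freshly distilled, since it drifts into conjugation on storage.

Step 1
Reactants: 1 dimethyl 2,3-O-isopropylidene-L-tartrate
Product: 3 twofold-symmetric diyne, via dialdehyde 2 (not isolated)
Conditions: i-Bu2AlH (2.2 equiv), CH2Cl2, −78 °C; then MeOH, K2CO3, dimethyl (1-diazo-2-oxopropyl)phosphonate, −78 °C → rt
Reagents that add atoms: dimethyl (1-diazo-2-oxopropyl)phosphonate, CC(=O)C(=[N+]=[N-])P(=O)(OC)OC
Why: Low-temperature hydride reduction stops at the chelated aluminium hemiacetal of each α-alkoxy ester, and the dialdehyde freed by methanol is homologated at once by the Ohira–Bestmann (Seyferth–Gilbert) reagent, the trans-dioxolane being the thermodynamically preferred arrangement under the mildly basic conditions.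

Step 2
Reactants: 3 twofold-symmetric diyne
Product: 5 mono-ynoate, via lithium acetylide 4 (not isolated)
Conditions: n-BuLi (1.0 equiv), THF, −78 °C; then ClCO2Me, −78 → 0 °C
Reagents that add atoms: methyl chloroformate, COC(=O)Cl
Why: Mono-lithiation and C-acylation of the acetylide desymmetrise the diyne without protecting groups because either alkyne gives the same ynoate; the mono-functionalisation is statistical, so unreacted 3 is recycled.

Step 3
Reactants: 5 mono-ynoate
Product: 7 Z-enoate, via alkenylcuprate 6 (not isolated)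
Conditions: Me2CuLi (2.5 equiv), THF, −78 °C; then MeOH, −78 °C
Reagents that add atoms: lithium dimethylcuprate, [Li+].C[Cu-]C
Why: Syn carbocupration of the ynoate (conjugate addition of the Gilman reagent) puts the methyl on C4 and copper on C3 on the same side, and protonation at −78 °C with retention should give the Z-enoate in which C5 and the ester are cis.

Step 4
Reactants: 7 Z-enoate
Product: 8 Z-allylic alcohol
Conditions: i-Bu2AlH (2.5 equiv), CH2Cl2, −78 °C
Reagents that add atoms: none
Why: 1,2-Hydride reduction of the conjugated ester gives the allylic alcohol without touching the alkene geometry, the acetonide or the terminal alkyne.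

Step 5
Reactants: 8 Z-allylic alcohol
Product: 9 TBS ether alkyne
Conditions: TBSCl, imidazole, CH2Cl2, 0 °C → rt
Reagents that add atoms: tert-butyldimethylsilyl chloride, CC(C)(C)[Si](C)(C)Cl
Why: Silyl ether formation masks the future aldehyde carbon through the organometallic steps that follow.

Step 6
Reactants: 9 TBS ether alkyne; 10 4-methylpent-3-enal
Product: 12 propargylic alcohols (C8 epimers), via lithium acetylide 11 (not isolated)
Conditions: n-BuLi, THF, −78 °C; then 10, −78 °C; H2O
Reagents that add atoms: none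
Why: 1,2-Addition of the lithium acetylide to the aldehyde at −78 °C outpaces enolisation and builds the C7–C8 bond; C8 is not controlled here and is set in step 8.

Step 7
Reactants: 12 propargylic alcohols (C8 epimers)
Product: 13 ynone
Conditions: Dess–Martin periodinane, pyridine, CH2Cl2, 0 °C
Reagents that add atoms: none
Why: Dess–Martin oxidation under buffered, non-basic conditions should give the ynone without moving the skipped C10=C11 alkene into conjugation.

Step 8
Reactants: 13 ynone
Product: 14 (S)-propargylic alcohol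
Conditions: Ru[(S,S)-TsNCH(Ph)CH(Ph)NH](p-cymene) (2 mol %), i-PrOH, 25 °C
Reagents that add atoms: none
Why: Noyori asymmetric transfer hydrogenation of alkynyl ketones is catalyst-controlled, and the (S,S)-complex is expected to give the (8S)-alcohol (the alkynyl group taking the role of the aryl group of aryl ketones) regardless of the remote dioxolane stereocentres.

Step 9
Reactants: 14 (S)-propargylic alcohol
Product: 15 (E)-alkenylstannane
Conditions: Bu3SnH, PdCl2(PPh3)2 (3 mol %), THF, 0 °C → rt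
Reagents that add atoms: tributyltin hydride, CCCC[SnH](CCCC)CCCC
Why: Palladium-catalysed hydrostannation adds H and SnBu3 syn, so C6 and C8 end up cis, and tin should go to C7, the alkyne carbon next to the free carbinol and the less hindered of the two.

Step 10
Reactants: 15 (E)-alkenylstannane
Product: 17 allylic 1,3-diol, via dilithio alkoxide 16 (not isolated)
Conditions: MeLi (3.2 equiv), THF, −78 → −20 °C; then (CH2O)n, −78 °C → rt; H2O
Reagents that add atoms: formaldehyde (from paraformaldehyde), C=O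
Why: Tin–lithium exchange with retention of alkene geometry gives a β-oxido alkenyllithium that does not eliminate, and its hydroxymethylation installs C7′ trans to C6.

Step 11
Reactants: 17 allylic 1,3-diol
Product: 18 mono-TES ether
Conditions: Et3SiCl (1.05 equiv), imidazole, CH2Cl2, −78 → −40 °C
Reagents that add atoms: chlorotriethylsilane, CC[Si](CC)(CC)Cl
Why: Kinetic silylation distinguishes the unhindered primary allylic hydroxyl from the secondary C8 hydroxyl flanked by the trisubstituted alkene.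

Step 12
Reactants: 18 mono-TES ether; 19 angelic acid
Product: 21 C8 angelate, via mixed anhydride 20 (not isolated)
Conditions: 19, 2,4,6-trichlorobenzoyl chloride, Et3N, toluene, 25 °C; then 18, 75 °C
Reagents that add atoms: none
Why: Yamaguchi-type esterification through the mixed anhydride, run without a nucleophilic catalyst, acylates C8–OH with retention and avoids the reversible conjugate addition that isomerises angelates to tiglates.

Step 13
Reactants: 21 C8 angelate
Product: 22 C7′ allylic alcohol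
Conditions: PPTS (cat.), MeOH/CH2Cl2, 0 °C
Reagents that add atoms: none
Why: Mild acid-catalysed methanolysis removes the primary triethylsilyl ether much faster than the primary TBS ether or the dioxolane.

Step 14
Reactants: 22 C7′ allylic alcohol
Product: 23 allylic bromide
Conditions: CBr4, PPh3, CH2Cl2, 0 °C
Reagents that add atoms: carbon tetrabromide, BrC(Br)(Br)Br
Why: The Appel reaction displaces the primary oxyphosphonium ion by bromide in an SN2 sense, without allylic transposition and without touching the esters or the silyl ether.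

Step 15
Reactants: 23 allylic bromide
Product: 24 hydroxy bromide
Conditions: HF·pyridine, THF, 0 °C
Reagents that add atoms: none
Why: Buffered hydrogen fluoride cleaves the primary TBS ether while the allylic bromide, which naked fluoride would displace, and the acetonide survive.

Step 16
Reactants: 24 hydroxy bromide
Product: 25 Z-enal allylic bromide
Conditions: MnO2, CH2Cl2, 25 °C
Reagents that add atoms: none
Why: MnO2 oxidises allylic alcohols under neutral heterogeneous conditions, which should give the Z-enal without Z/E isomerisation and leave the allylic bromide intact.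

Step 17
Reactants: 25 Z-enal allylic bromide
Product: 27 cyclohexenol, via allylchromium 26 (not isolated)
Conditions: CrCl2 (6 equiv), THF, rt, syringe-pump addition of 25 (final 0.005 M); then H2O
Reagents that add atoms: none
Why: Two single-electron transfers from divalent chromium turn the C7′–Br bond into the allylchromium 26 (trivalent chromium), whose γ-carbon C1 adds to the chromium-bound C2 aldehyde through a chair-like six-membered Zimmerman–Traxler array, so that the double bond moves to C7=CH2; the closest known reaction type is the intramolecular Nozaki–Hiyama allylation of aldehydes by allylic bromides. The carbocycle closes in the 6-exo-trig mode at the carbonyl carbon, the Z-enal holding C2 and C5 on the same side of C3=C4 so that the termini can meet, and conjugate attack at C4 is excluded because it would give a four-membered ring. C2 is set by the (E)-allyl geometry: the tether occupies equatorial sites on the chair, the bicyclic transition state is trans-fused and the C1/C2 relationship becomes trans (anti). C1 is set by the trans-dioxolane, which admits only the half-chair with C5–O and C6–O diequatorial, so that the C7 unit ends up equatorial and anti to the C6–O bond, the same sense as in additions of allylchromium reagents that carry a dioxolanyl group on the γ-carbon. The step needs chemoselective allyl transfer beside an angelate, an acetonide and an enal, which the low basicity and aldehyde selectivity of allylchromium reagents provide, and it needs cyclisation to beat dimerisation and loss of the C6 oxygen by elimination, which slow addition at high dilution and the fast six-membered ring closure should secure.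

Step 18
Reactants: 27 cyclohexenol
Product: 28 C2 acetate
Conditions: Ac2O, pyridine, DMAP (cat.), CH2Cl2, 0 °C → rt
Reagents that add atoms: acetic anhydride, CC(=O)OC(C)=O
Why: DMAP-catalysed acetylation of the equatorial allylic alcohol installs the C2 acetate and removes the only hydroxyl that could later be oxidised or direct an oxidant to the wrong face.

Step 19
Reactants: 28 C2 acetate
Product: 29 C5/C6 diol
Conditions: AcOH/H2O (4:1), 35 °C
Reagents that add atoms: none
Why: Acid-catalysed hydrolysis of the strained trans-fused dioxolane proceeds under conditions too mild to ionise the allylic esters.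

Step 20
Reactants: 29 C5/C6 diol
Product: 30 hydroxy enone
Conditions: MnO2, CH2Cl2, 25 °C
Reagents that add atoms: none
Why: MnO2 oxidises only the allylic C5 hydroxyl, which differentiates the two hydroxyls of the diol and gives the carvone-type enone.

Step 21
Reactants: 30 hydroxy enone
Product: 31 enone diacetate
Conditions: Ac2O, pyridine, DMAP (cat.), CH2Cl2, 0 °C
Reagents that add atoms: acetic anhydride, CC(=O)OC(C)=O
Why: Acyl transfer to the remaining C6 hydroxyl completes the acetate pattern, and C6 should not epimerise because its substituent is already equatorial.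

Step 22
Reactants: 31 enone diacetate
Product: 32 C5 allylic alcohol
Conditions: NaBH4, CeCl3·7H2O, MeOH, −78 °C
Reagents that add atoms: none
Why: Luche reduction gives clean 1,2-reduction, and axial hydride attack on the half-chair (as in carvone to cis-carveol) should return the pseudo-equatorial C5 alcohol cis to the C1 side chain and trans to the C6 acetate.

Step 23
Reactants: 32 C5 allylic alcohol
Product: 33 epoxy alcohol
Conditions: VO(acac)2 (5 mol %), t-BuOOH (in decane), CH2Cl2, 0 → 25 °C
Reagents that add atoms: tert-butyl hydroperoxide, CC(C)(C)OO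
Why: Vanadium-catalysed hydroxyl-directed epoxidation delivers oxygen to the C3=C4 face syn to the allylic C5 hydroxyl, that is anti to both acetates and cis to the side chain, and leaves the prenyl, exocyclic and angelate alkenes alone; this sets C3 and C4.

Step 24
Reactants: 33 epoxy alcohol
Product: 34 target CNP0298051.3
Conditions: Dess–Martin periodinane, pyridine, CH2Cl2, 0 °C → rt
Reagents that add atoms: none
Why: Buffered Dess–Martin oxidation of the epoxy alcohol gives the α,β-epoxy ketone without opening the oxirane or epimerising C6.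

Compound list

1 | dimethyl (4R,5R)-2,2-dimethyl-1,3-dioxolane-4,5-dicarboxylate | COC(=O)[C@@H]1OC(C)(C)O[C@H]1C(=O)OC | starting material
2 | (4R,5R)-2,2-dimethyl-1,3-dioxolane-4,5-dicarbaldehyde | O=C[C@@H]1OC(C)(C)O[C@H]1C=O | intermediate (not isolated)
3 | (4S,5S)-4,5-diethynyl-2,2-dimethyl-1,3-dioxolane | C#C[C@@H]1OC(C)(C)O[C@H]1C#C | intermediate
4 | {[(4S,5S)-5-ethynyl-2,2-dimethyl-1,3-dioxolan-4-yl]ethynyl}lithium | [Li]C#C[C@@H]1OC(C)(C)O[C@H]1C#C | intermediate (not isolated)
5 | methyl 3-[(4S,5S)-5-ethynyl-2,2-dimethyl-1,3-dioxolan-4-yl]prop-2-ynoate | COC(=O)C#C[C@@H]1OC(C)(C)O[C@H]1C#C | intermediate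
6 | lithium methyl{(1E)-2-[(4S,5S)-5-ethynyl-2,2-dimethyl-1,3-dioxolan-4-yl]-1-(methoxycarbonyl)prop-1-en-1-yl}cuprate (Cu cis to the new methyl) | [Li+].C[Cu-]/C(C(=O)OC)=C(\C)[C@@H]1OC(C)(C)O[C@H]1C#C | intermediate (not isolated)
7 | methyl (2Z)-3-[(4S,5S)-5-ethynyl-2,2-dimethyl-1,3-dioxolan-4-yl]but-2-enoate | COC(=O)/C=C(C)\[C@@H]1OC(C)(C)O[C@H]1C#C | intermediate
8 | (2Z)-3-[(4S,5S)-5-ethynyl-2,2-dimethyl-1,3-dioxolan-4-yl]but-2-en-1-ol | OC/C=C(C)\[C@@H]1OC(C)(C)O[C@H]1C#C | intermediate
9 | tert-butyl{[(2Z)-3-[(4S,5S)-5-ethynyl-2,2-dimethyl-1,3-dioxolan-4-yl]but-2-en-1-yl]oxy}dimethylsilane | CC(C)(C)[Si](C)(C)OC/C=C(C)\[C@@H]1OC(C)(C)O[C@H]1C#C | intermediate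
10 | 4-methylpent-3-enal | CC(C)=CCC=O | starting material
11 | lithium acetylide of 9 | CC(C)(C)[Si](C)(C)OC/C=C(C)\[C@@H]1OC(C)(C)O[C@H]1C#C[Li] | intermediate (not isolated)
12 | 1-{(4S,5S)-5-[(2Z)-4-{[tert-butyl(dimethyl)silyl]oxy}but-2-en-2-yl]-2,2-dimethyl-1,3-dioxolan-4-yl}-6-methylhept-5-en-1-yn-3-ol (both C8 epimers) | CC(C)(C)[Si](C)(C)OC/C=C(C)\[C@@H]1OC(C)(C)O[C@H]1C#CC(O)CC=C(C)C | intermediate
13 | 1-{(4S,5S)-5-[(2Z)-4-{[tert-butyl(dimethyl)silyl]oxy}but-2-en-2-yl]-2,2-dimethyl-1,3-dioxolan-4-yl}-6-methylhept-5-en-1-yn-3-one | CC(C)(C)[Si](C)(C)OC/C=C(C)\[C@@H]1OC(C)(C)O[C@H]1C#CC(=O)CC=C(C)C | intermediate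
14 | (3S)-1-{(4S,5S)-5-[(2Z)-4-{[tert-butyl(dimethyl)silyl]oxy}but-2-en-2-yl]-2,2-dimethyl-1,3-dioxolan-4-yl}-6-methylhept-5-en-1-yn-3-ol | CC(C)(C)[Si](C)(C)OC/C=C(C)\[C@@H]1OC(C)(C)O[C@H]1C#C[C@@H](O)CC=C(C)C | intermediate
15 | (1E,3S)-1-{(4S,5S)-5-[(2Z)-4-{[tert-butyl(dimethyl)silyl]oxy}but-2-en-2-yl]-2,2-dimethyl-1,3-dioxolan-4-yl}-6-methyl-2-(tributylstannyl)hepta-1,5-dien-3-ol | CC(C)(C)[Si](C)(C)OC/C=C(C)\[C@@H]1OC(C)(C)O[C@H]1/C=C(/[Sn](CCCC)(CCCC)CCCC)[C@@H](O)CC=C(C)C | intermediate
16 | dilithio derivative of the destannylated diene (C7–Li, C8–OLi; 1Z,3S) | CC(C)(C)[Si](C)(C)OC/C=C(C)\[C@@H]1OC(C)(C)O[C@H]1/C=C(/[Li])[C@@H](O[Li])CC=C(C)C | intermediate (not isolated)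
17 | (2Z,3S)-2-({(4S,5S)-5-[(2Z)-4-{[tert-butyl(dimethyl)silyl]oxy}but-2-en-2-yl]-2,2-dimethyl-1,3-dioxolan-4-yl}methylidene)-6-methylhept-5-ene-1,3-diol | CC(C)(C)[Si](C)(C)OC/C=C(C)\[C@@H]1OC(C)(C)O[C@H]1/C=C(/CO)[C@@H](O)CC=C(C)C | intermediate
18 | (1Z,3S)-1-{(4S,5S)-5-[(2Z)-4-{[tert-butyl(dimethyl)silyl]oxy}but-2-en-2-yl]-2,2-dimethyl-1,3-dioxolan-4-yl}-6-methyl-2-{[(triethylsilyl)oxy]methyl}hepta-1,5-dien-3-ol | CC(C)(C)[Si](C)(C)OC/C=C(C)\[C@@H]1OC(C)(C)O[C@H]1/C=C(/CO[Si](CC)(CC)CC)[C@@H](O)CC=C(C)C | intermediate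
19 | angelic acid, (2Z)-2-methylbut-2-enoic acid | C/C=C(/C)C(=O)O | starting material
20 | (2Z)-2-methylbut-2-enoic 2,4,6-trichlorobenzoic anhydride | C/C=C(/C)C(=O)OC(=O)c1c(Cl)cc(Cl)cc1Cl | intermediate (not isolated)
21 | (1Z,3S)-1-{(4S,5S)-5-[(2Z)-4-{[tert-butyl(dimethyl)silyl]oxy}but-2-en-2-yl]-2,2-dimethyl-1,3-dioxolan-4-yl}-6-methyl-2-{[(triethylsilyl)oxy]methyl}hepta-1,5-dien-3-yl (2Z)-2-methylbut-2-enoate | CC(C)(C)[Si](C)(C)OC/C=C(C)\[C@@H]1OC(C)(C)O[C@H]1/C=C(/CO[Si](CC)(CC)CC)[C@H](CC=C(C)C)OC(=O)/C(C)=C\C | intermediate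
22 | (1Z,3S)-1-{(4S,5S)-5-[(2Z)-4-{[tert-butyl(dimethyl)silyl]oxy}but-2-en-2-yl]-2,2-dimethyl-1,3-dioxolan-4-yl}-2-(hydroxymethyl)-6-methylhepta-1,5-dien-3-yl (2Z)-2-methylbut-2-enoate | CC(C)(C)[Si](C)(C)OC/C=C(C)\[C@@H]1OC(C)(C)O[C@H]1/C=C(/CO)[C@H](CC=C(C)C)OC(=O)/C(C)=C\C | intermediate
23 | (1E,3S)-2-(bromomethyl)-1-{(4S,5S)-5-[(2Z)-4-{[tert-butyl(dimethyl)silyl]oxy}but-2-en-2-yl]-2,2-dimethyl-1,3-dioxolan-4-yl}-6-methylhepta-1,5-dien-3-yl (2Z)-2-methylbut-2-enoate | CC(C)(C)[Si](C)(C)OC/C=C(C)\[C@@H]1OC(C)(C)O[C@H]1/C=C(/CBr)[C@H](CC=C(C)C)OC(=O)/C(C)=C\C | intermediate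
24 | (1E,3S)-2-(bromomethyl)-1-{(4S,5S)-5-[(2Z)-4-hydroxybut-2-en-2-yl]-2,2-dimethyl-1,3-dioxolan-4-yl}-6-methylhepta-1,5-dien-3-yl (2Z)-2-methylbut-2-enoate | OC/C=C(C)\[C@@H]1OC(C)(C)O[C@H]1/C=C(/CBr)[C@H](CC=C(C)C)OC(=O)/C(C)=C\C | intermediate
25 | (1E,3S)-2-(bromomethyl)-6-methyl-1-{(4S,5S)-2,2-dimethyl-5-[(2Z)-4-oxobut-2-en-2-yl]-1,3-dioxolan-4-yl}hepta-1,5-dien-3-yl (2Z)-2-methylbut-2-enoate (key-step precursor) | O=C/C=C(C)\[C@@H]1OC(C)(C)O[C@H]1/C=C(CBr)\[C@H](CC=C(C)C)OC(=O)/C(C)=C\C | intermediate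
26 | allylchromium dichloride formed from 25 (CrCl2 on C7′, E-allyl) | O=C/C=C(C)\[C@@H]1OC(C)(C)O[C@H]1/C=C(C[Cr](Cl)Cl)\[C@H](CC=C(C)C)OC(=O)/C(C)=C\C | intermediate (not isolated)
27 | (3S)-2-[(3aS,4R,5S,7aS)-5-hydroxy-2,2,7-trimethyl-3a,4,5,7a-tetrahydro-1,3-benzodioxol-4-yl]-6-methylhepta-1,5-dien-3-yl (2Z)-2-methylbut-2-enoate (key-step product; C2–OH and C6–O on one face, C1 side chain and C5–O on the other) | C=C([C@@H]1[C@@H](O)C=C(C)[C@@H]2OC(C)(C)O[C@@H]12)[C@H](CC=C(C)C)OC(=O)/C(C)=C\C | intermediate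
28 | (3S)-2-[(3aS,4R,5S,7aS)-5-(acetyloxy)-2,2,7-trimethyl-3a,4,5,7a-tetrahydro-1,3-benzodioxol-4-yl]-6-methylhepta-1,5-dien-3-yl (2Z)-2-methylbut-2-enoate | C=C([C@@H]1[C@@H](OC(C)=O)C=C(C)[C@@H]2OC(C)(C)O[C@@H]12)[C@H](CC=C(C)C)OC(=O)/C(C)=C\C | intermediate
29 | C2 acetate C5,C6-diol, route locants (1S,2S,5S,6S,8S): cyclohex-3-ene with C1 side chain (α), C2–OAc (β), C4–Me, C5–OH (α), C6–OH (β), C8 angelate | C=C([C@@H]1[C@@H](OC(C)=O)C=C(C)[C@H](O)[C@H]1O)[C@H](CC=C(C)C)OC(=O)/C(C)=C\C | intermediate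
30 | 6-hydroxy enone, route locants (1S,2S,6S,8S): C5 ketone conjugated with C3=C4, C2–OAc, C6–OH | C=C([C@@H]1[C@@H](OC(C)=O)C=C(C)C(=O)[C@H]1O)[C@H](CC=C(C)C)OC(=O)/C(C)=C\C | intermediate
31 | enone diacetate, route locants (1R,2S,6S,8S): C5 ketone, C2–OAc, C6–OAc | C=C([C@@H]1[C@@H](OC(C)=O)C=C(C)C(=O)[C@H]1OC(C)=O)[C@H](CC=C(C)C)OC(=O)/C(C)=C\C | intermediate
32 | C5 allylic alcohol diacetate, route locants (1R,2S,5S,6S,8S): C5–OH cis to the C1 side chain, trans to C6–OAc | C=C([C@@H]1[C@@H](OC(C)=O)C=C(C)[C@H](O)[C@H]1OC(C)=O)[C@H](CC=C(C)C)OC(=O)/C(C)=C\C | intermediate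
33 | epoxy alcohol, route locants (1S,2R,3S,4R,5R,6S,8S): 3,4-epoxide cis to C5–OH and to the side chain, trans to both acetates | C=C([C@@H]1[C@@H](OC(C)=O)[C@@H]2O[C@]2(C)[C@H](O)[C@H]1OC(C)=O)[C@H](CC=C(C)C)OC(=O)/C(C)=C\C | intermediate
34 | CNP0298051.3, route locants (1R,2R,3S,4S,6S,8S): 2,6-diacetoxy-3,4-epoxy-4-methyl-5-oxocyclohexane carrying at C1 the 1-methylidene-(8S)-8-angeloyloxy-prenylmethyl chain | C=C([C@@H]1[C@@H](OC(C)=O)[C@@H]2O[C@]2(C)C(=O)[C@H]1OC(C)=O)[C@H](CC=C(C)C)OC(=O)/C(C)=C\C | target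

Total step count: 24. Longest linear sequence: 24 steps (1 to 34; 10 and 19 are purchased).

Steps most likely to fail

Step 17 (key ring closure). The allylchromium may shed the C6 oxygen by elimination toward a diene, couple intermolecularly, or close through a boat-like array with erosion of C2 control. The fallback forms the same C1–C2 bond by Lewis-acid activation of the aldehyde and sets out from 15. Iododestannylation (I2, CH2Cl2, 0 °C) would give the alkenyl iodide F1 with retention. Kumada coupling with Me3SiCH2MgCl (Pd(PPh3)4, THF) would give the allylsilane F2. Angeloylation as in step 12 would give the ester F3, HF·pyridine the C2 alcohol F4 and MnO2 the Z-enal allylsilane F5. BF3·OEt2 (CH2Cl2, −78 °C) would then trigger an intramolecular Hosomi–Sakurai allylation in which the trans-dioxolane still enforces the diequatorial half-chair. This returns to the route at 27.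

Step 9 (hydrostannation). Regiocontrol may be poor, since both alkyne carbons carry a propargylic oxygen and tin could be delivered to C1 as well as C7. The fallback moves the directing hydroxyl to C7′ and sets out from 9. Lithiation and trapping with (CH2O)n would give the primary propargylic alcohol F6. Hydroxyl-directed ruthenium-catalysed trans-hydrostannation ([Cp*RuCl]4, Bu3SnH, CH2Cl2) would place tin on C7 next to the free hydroxyl and cis to C6, giving the (Z)-stannane F7. Tin–lithium exchange (MeLi, 3 equiv) and addition to 10 would give the diols F8 (C8 epimers) with C8 cis to C6. Et3SiCl and imidazole would give the primary silyl ethers F9, and Dess–Martin oxidation the enone F10. Corey–Bakshi–Shibata reduction with the (R)-methyl oxazaborolidine and catecholborane would set (8S) and return to the route at 18.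

Step 12 (angeloylation). Acylation of the hindered C8 carbinol may be slow, and prolonged heating may isomerise the angeloyl unit to the tigloyl isomer. The fallback builds the Z-alkene on the molecule and sets out from 18. Steglich esterification with 2-[bis(2,2,2-trifluoroethoxy)phosphoryl]propanoic acid (DCC, DMAP, CH2Cl2) would give the phosphonopropionate F11. Still–Gennari olefination (KN(SiMe3)2, 18-crown-6, THF, −78 °C; then acetaldehyde) would deliver the (Z)-2-methylbut-2-enoate and return to the route at 21.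

Further compounds

F1 | step 17 | (1E,3S)-1-{(4S,5S)-5-[(2Z)-4-{[tert-butyl(dimethyl)silyl]oxy}but-2-en-2-yl]-2,2-dimethyl-1,3-dioxolan-4-yl}-2-iodo-6-methylhepta-1,5-dien-3-ol | CC(C)(C)[Si](C)(C)OC/C=C(C)\[C@@H]1OC(C)(C)O[C@H]1/C=C(/I)[C@@H](O)CC=C(C)C
F2 | step 17 | (1E,3S)-1-{(4S,5S)-5-[(2Z)-4-{[tert-butyl(dimethyl)silyl]oxy}but-2-en-2-yl]-2,2-dimethyl-1,3-dioxolan-4-yl}-6-methyl-2-[(trimethylsilyl)methyl]hepta-1,5-dien-3-ol | CC(C)(C)[Si](C)(C)OC/C=C(C)\[C@@H]1OC(C)(C)O[C@H]1/C=C(/C[Si](C)(C)C)[C@@H](O)CC=C(C)C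
F3 | step 17 | angelate of F2 (C2–OTBS, C7′–SiMe3, C8–OAng) | CC(C)(C)[Si](C)(C)OC/C=C(C)\[C@@H]1OC(C)(C)O[C@H]1/C=C(/C[Si](C)(C)C)[C@H](CC=C(C)C)OC(=O)/C(C)=C\C
F4 | step 17 | C2 alcohol from F3 (Z-allylic alcohol, allylsilane, C8–OAng) | OC/C=C(C)\[C@@H]1OC(C)(C)O[C@H]1/C=C(/C[Si](C)(C)C)[C@H](CC=C(C)C)OC(=O)/C(C)=C\C
F5 | step 17 | Z-enal allylsilane (C2 aldehyde, C7′–SiMe3, C8–OAng) | O=C/C=C(C)\[C@@H]1OC(C)(C)O[C@H]1/C=C(/C[Si](C)(C)C)[C@H](CC=C(C)C)OC(=O)/C(C)=C\C
F6 | step 9 | 3-{(4S,5S)-5-[(2Z)-4-{[tert-butyl(dimethyl)silyl]oxy}but-2-en-2-yl]-2,2-dimethyl-1,3-dioxolan-4-yl}prop-2-yn-1-ol | CC(C)(C)[Si](C)(C)OC/C=C(C)\[C@@H]1OC(C)(C)O[C@H]1C#CCO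
F7 | step 9 | (2Z)-3-{(4S,5S)-5-[(2Z)-4-{[tert-butyl(dimethyl)silyl]oxy}but-2-en-2-yl]-2,2-dimethyl-1,3-dioxolan-4-yl}-2-(tributylstannyl)prop-2-en-1-ol | CC(C)(C)[Si](C)(C)OC/C=C(C)\[C@@H]1OC(C)(C)O[C@H]1/C=C(\[Sn](CCCC)(CCCC)CCCC)CO
F8 | step 9 | C8-epimeric mixture corresponding to diol 17 | CC(C)(C)[Si](C)(C)OC/C=C(C)\[C@@H]1OC(C)(C)O[C@H]1/C=C(/CO)C(O)CC=C(C)C
F9 | step 9 | C8-epimeric mixture corresponding to mono-TES ether 18 | CC(C)(C)[Si](C)(C)OC/C=C(C)\[C@@H]1OC(C)(C)O[C@H]1/C=C(/CO[Si](CC)(CC)CC)C(O)CC=C(C)C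
F10 | step 9 | (1Z)-1-{(4S,5S)-5-[(2Z)-4-{[tert-butyl(dimethyl)silyl]oxy}but-2-en-2-yl]-2,2-dimethyl-1,3-dioxolan-4-yl}-6-methyl-2-{[(triethylsilyl)oxy]methyl}hepta-1,5-dien-3-one | CC(C)(C)[Si](C)(C)OC/C=C(C)\[C@@H]1OC(C)(C)O[C@H]1/C=C(/CO[Si](CC)(CC)CC)C(=O)CC=C(C)C
F11 | step 12 | 2-[bis(2,2,2-trifluoroethoxy)phosphoryl]propanoate of 18 (both epimers at the phosphonate-bearing carbon) | CC(C)(C)[Si](C)(C)OC/C=C(C)\[C@@H]1OC(C)(C)O[C@H]1/C=C(/CO[Si](CC)(CC)CC)[C@H](CC=C(C)C)OC(=O)C(C)P(=O)(OCC(F)(F)F)OCC(F)(F)F
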